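**Retrosynthetic overview**
- The target is reached by cleaving six methyl ethers of a 1-(4-hydroxyphenyl)naphthalene, which comes from dehydrogenation of a trans-1-aryl-1,2-dihydronaphthalene.
- The strategy rests on C1 and C2 of ring B. C1 carries the 4-hydroxyphenyl ring, so it is doubly benzylic and para to a phenol OH, the exocyclic carbon of a latent para-quinone methide. C2 carries an aroyl group and is an enolisable ketone alpha carbon, so C1–C2 is cut as an intramolecular 1,6-addition.
- The cyclisation precursor is an (E)-2-arylidene-1,4-diaryl-1,4-diketone with a free 4-hydroxybenzyl group. Its C3=C4 bond comes from a Wittig olefination between the PBu3 ylide of a 1,2-diaroylethylene and 2-(4-acetoxybenzyl)-4,5-dimethoxybenzaldehyde.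
- The aldehyde comes from a Negishi coupling of a benzylzinc reagent with 2-bromo-4,5-dimethoxybenzaldehyde; the diaroylethylene comes from a twofold Friedel–Crafts acylation with fumaryl chloride.
- Ring order: the benzo ring A, the 4-hydroxyphenyl ring and both resorcinol rings are bought. Ring B is the only ring formed (step 5) and is made aromatic in step 6.

Key step: step 5

Remark: the target has no stereocentre, so the dihydronaphthalene of the key step is carried as a racemate, and the phenol that triggers the key step is masked as its acetate until step 4.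

Step 1
Reactants: 1 fumaryl chloride; 2 1,3-dimethoxybenzene (2.1 equiv)
Product: 3 (E)-1,4-bis(2,4-dimethoxyphenyl)but-2-ene-1,4-dione
Conditions: AlCl3 (2.3 equiv), CH2Cl2, 0 °C to rt; ice/aq. HCl work-up
Reagents that add atoms: none
Why: Twofold Friedel–Crafts acylation, in which each acyl chloride end attacks 1,3-dimethoxybenzene at C4 (para to one methoxy, ortho to the other; C2 is flanked by both and hindered), and low temperature with little excess AlCl3 should avoid chelation-assisted loss of the ortho methyl ethers.

Step 2
Reactants: 4 4-(chloromethyl)phenyl acetate; 5 2-bromo-4,5-dimethoxybenzaldehyde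
Product: 7 4-(2-formyl-4,5-dimethoxybenzyl)phenyl acetate, via (4-acetoxybenzyl)zinc chloride 6 (not isolated)
Conditions: Zn dust, LiCl, THF, 25 °C; then 5, Pd(OAc)2 (2 mol%), SPhos (4 mol%), THF, 25–40 °C
Reagents that add atoms: none
Why: Negishi cross-coupling, in which LiCl-assisted zinc insertion into the benzylic C–Cl bond tolerates the aryl acetate and the palladium-catalysed coupling at the C–Br bond (activated by the ortho formyl group) should outrun uncatalysed addition of the benzylzinc reagent to the electron-rich, deactivated aldehyde.

Step 3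
Reactants: 3 (E)-1,4-bis(2,4-dimethoxyphenyl)but-2-ene-1,4-dione; 7 4-(2-formyl-4,5-dimethoxybenzyl)phenyl acetate
Product: 9 (E)-2-[2-(4-acetoxybenzyl)-4,5-dimethoxybenzylidene]-1,4-bis(2,4-dimethoxyphenyl)butane-1,4-dione, via tributylphosphonium ylide 8 (not isolated)
Conditions: PBu3 (1.1 equiv), toluene, 0 °C to rt; then 7, 80 °C
Reagents that add atoms: none
Why: Wittig olefination with a ylide made in the flask (phosphine conjugate addition to the 1,2-diaroylethylene, then proton shift, as known for maleimides, fumarates and diaroylethylenes), which under thermodynamic control should place the aryl group trans to the aroyl group (E), that is cis to the CH2C(=O)Ar arm as the ring closure requires.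

Step 4
Reactants: 9 (E)-2-[2-(4-acetoxybenzyl)-4,5-dimethoxybenzylidene]-1,4-bis(2,4-dimethoxyphenyl)butane-1,4-dione
Product: 10 (E)-2-[2-(4-hydroxybenzyl)-4,5-dimethoxybenzylidene]-1,4-bis(2,4-dimethoxyphenyl)butane-1,4-dione
Conditions: K2CO3 (0.2 equiv), MeOH/THF 1:1, 0 °C; AcOH quench
Reagents that add atoms: none
Why: Base-catalysed transesterification (Zemplén-type methanolysis), in which the aryl acetate with its phenoxide leaving group should be cleaved within minutes at 0 °C, faster than enolisation of the C2 methylene or methoxide addition to the hindered enone, while the methyl ethers are inert.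

Step 5
Reactants: 10 (E)-2-[2-(4-hydroxybenzyl)-4,5-dimethoxybenzylidene]-1,4-bis(2,4-dimethoxyphenyl)butane-1,4-dione
Product: 12 racemic trans-(1RS,2SR)-2,3-bis(2,4-dimethoxybenzoyl)-1-(4-hydroxyphenyl)-6,7-dimethoxy-1,2-dihydronaphthalene, via para-quinone methide 11 (not isolated)
Conditions: Ag2O (1.1 equiv), 4 Å MS, CH2Cl2 (0.01 M), rt, dark; then DBU (0.1 equiv), 0 °C to rt
Reagents that add atoms: none
Why: Ag2O removes two electrons from the only phenol of 10 and the doubly benzylic CH2 para to it loses a proton, giving quinone methide 11, which has no hydrogen that would let it tautomerise to a styrene; DBU then forms the cross-conjugated dienolate of the C2 methylene (alpha to one aryl ketone, allylic to the C3=C4 enone), whose alpha carbon adds 1,6 to the methide carbon, forming C1–C2 and restoring the phenol. The closest known reaction type is the base-mediated 1,6-conjugate addition of ketone enolates and other carbon acids to para-quinone methides, including those made in the flask from 4-hydroxydiarylmethanes with Ag2O or DDQ. Ring B closes in a 6-(enolexo)-exo-trig mode; attack through the gamma carbon of the dienolate cannot compete because it would give a four-membered ring. C1 and C2 are set in the same bond-forming event, and the trans relation is expected under thermodynamic control, since C2 stays epimerisable under DBU and the trans isomer can hold the 1-aryl group pseudoaxial, away from the peri C8–H, with the 2-aroyl group on the opposite face; both centres are erased in step 6, so a cis/trans mixture costs nothing. The step needs chemoselective oxidation at the diarylmethane carbon, secured by the single free phenol (every other oxygen is a methyl ether or a ketone), and ring closure ahead of oligomerisation of the quinone methide, secured by the E double bond that holds the CH2C(=O)Ar arm beside the methide carbon and by high dilution. Any over-oxidised material should be the naphthalene that step 6 makes anyway.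

Step 6
Reactants: 12 racemic trans-2,3-bis(2,4-dimethoxybenzoyl)-1-(4-hydroxyphenyl)-6,7-dimethoxy-1,2-dihydronaphthalene
Product: 13 2,3-bis(2,4-dimethoxybenzoyl)-1-(4-hydroxyphenyl)-6,7-dimethoxynaphthalene
Conditions: DDQ (1.1 equiv), 1,4-dioxane, rt to 60 °C
Reagents that add atoms: none
Why: DDQ dehydrogenation, in which hydride abstraction from C1 (doubly benzylic and para to the phenol OH) is followed by loss of the acidic C2 proton, driven by the gain of naphthalene aromaticity and removing both stereocentres.

Step 7
Reactants: 13 2,3-bis(2,4-dimethoxybenzoyl)-1-(4-hydroxyphenyl)-6,7-dimethoxynaphthalene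
Product: 14 2,3-bis(2,4-dihydroxybenzoyl)-1-(4-hydroxyphenyl)naphthalene-6,7-diol (CNP0304576.0)
Conditions: BBr3 (14 equiv), CH2Cl2, −78 °C to rt; MeOH then H2O, under argon
Reagents that add atoms: none
Why: Lewis acid cleavage of aryl methyl ethers, in which BBr3 complexes each methoxy oxygen and bromide removes the methyl group (the two methoxy groups ortho to the ketones assisted by chelation), and hydrolysis of the aryl borates on work-up should release all seven phenols without touching the diaryl ketones.

**Compound list**
1 | fumaryl chloride | O=C(Cl)/C=C/C(=O)Cl | starting material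
2 | 1,3-dimethoxybenzene | COc1cccc(OC)c1 | starting material
3 | (E)-1,4-bis(2,4-dimethoxyphenyl)but-2-ene-1,4-dione | COc1ccc(C(=O)/C=C/C(=O)c2ccc(OC)cc2OC)c(OC)c1 | intermediate
4 | 4-(chloromethyl)phenyl acetate | CC(=O)Oc1ccc(CCl)cc1 | starting material
5 | 2-bromo-4,5-dimethoxybenzaldehyde | COc1cc(Br)c(C=O)cc1OC | starting material
6 | (4-acetoxybenzyl)zinc chloride (LiCl-solubilised, in THF) | CC(=O)Oc1ccc(C[Zn]Cl)cc1 | intermediate
7 | 4-(2-formyl-4,5-dimethoxybenzyl)phenyl acetate | CC(=O)Oc1ccc(Cc2cc(OC)c(OC)cc2C=O)cc1 | intermediate
8 | 1,4-bis(2,4-dimethoxyphenyl)-2-(tributyl-λ5-phosphanylidene)butane-1,4-dione | CCCCP(CCCC)(CCCC)=C(CC(=O)c1ccc(OC)cc1OC)C(=O)c1ccc(OC)cc1OC | intermediate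
9 | (E)-2-[2-(4-acetoxybenzyl)-4,5-dimethoxybenzylidene]-1,4-bis(2,4-dimethoxyphenyl)butane-1,4-dione | COc1ccc(C(=O)C/C(=C\c2cc(OC)c(OC)cc2Cc2ccc(OC(C)=O)cc2)C(=O)c2ccc(OC)cc2OC)c(OC)c1 | intermediate
10 | (E)-2-[2-(4-hydroxybenzyl)-4,5-dimethoxybenzylidene]-1,4-bis(2,4-dimethoxyphenyl)butane-1,4-dione | COc1ccc(C(=O)C/C(=C\c2cc(OC)c(OC)cc2Cc2ccc(O)cc2)C(=O)c2ccc(OC)cc2OC)c(OC)c1 | intermediate
11 | (E)-2-{4,5-dimethoxy-2-[(4-oxocyclohexa-2,5-dien-1-ylidene)methyl]benzylidene}-1,4-bis(2,4-dimethoxyphenyl)butane-1,4-dione | COc1ccc(C(=O)C/C(=C\c2cc(OC)c(OC)cc2C=C2C=CC(=O)C=C2)C(=O)c2ccc(OC)cc2OC)c(OC)c1 | intermediate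
12 | racemic trans-(1RS,2SR)-2,3-bis(2,4-dimethoxybenzoyl)-1-(4-hydroxyphenyl)-6,7-dimethoxy-1,2-dihydronaphthalene (the 1S,2R enantiomer is drawn) | O=C(c1ccc(OC)cc1OC)C1=Cc2cc(OC)c(OC)cc2[C@H](c2ccc(O)cc2)[C@H]1C(=O)c1ccc(OC)cc1OC | intermediate
13 | 2,3-bis(2,4-dimethoxybenzoyl)-1-(4-hydroxyphenyl)-6,7-dimethoxynaphthalene | O=C(c1ccc(OC)cc1OC)c1cc2cc(OC)c(OC)cc2c(-c2ccc(O)cc2)c1C(=O)c1ccc(OC)cc1OC | intermediate
14 | 2,3-bis(2,4-dihydroxybenzoyl)-1-(4-hydroxyphenyl)naphthalene-6,7-diol | O=C(c1ccc(O)cc1O)c1cc2cc(O)c(O)cc2c(-c2ccc(O)cc2)c1C(=O)c1ccc(O)cc1O | target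

**Step count**
Total step count: 7. Longest linear sequence: 6 steps (steps 2 to 7 from 4 and 5, or steps 1 and 3 to 7 from 1 and 2).

**Steps most likely to fail**

Step 5. The transient quinone methide may oligomerise, or phenoxy radicals may couple, before the C2 dienolate closes ring B. Fallback: setting out from 10, the quinone methide is generated with DDQ (1.05 equiv) in CH2Cl2/MeOH at 0 °C, where methanol should capture it at once. This gives racemic (E)-2-{2-[(4-hydroxyphenyl)(methoxy)methyl]-4,5-dimethoxybenzylidene}-1,4-bis(2,4-dimethoxyphenyl)butane-1,4-dione F1, a stable quinone methide surrogate that can be purified. Treating it with BF3·OEt2 (or Sc(OTf)3) in CH2Cl2 at −40 °C re-ionises it to the diarylmethyl cation (the O-protonated quinone methide), which alkylates the enol of the C2 ketone intramolecularly. This is the known acid-mediated SN1 alkylation of a ketone by a benzhydryl ether, so the ring is closed by a cationic instead of an anionic pathway. The fallback returns to the route at 12.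

Step 3. Olefination of the electron-rich, ortho-substituted aldehyde by the stabilised, alpha-branched ylide may be slow, with loss of ylide through side reactions of the phosphonium enolate and erosion of the double-bond geometry. Fallback: setting out from 3, base-catalysed phospha-Michael addition of diethyl phosphite (DBU cat., THF, rt) should give diethyl [1,4-bis(2,4-dimethoxyphenyl)-1,4-dioxobutan-2-yl]phosphonate F2. Horner–Wadsworth–Emmons olefination of 7 with it under Masamune–Roush conditions (LiCl, DBU, MeCN, rt) uses a more nucleophilic phosphonate carbanion, is E-selective and spares the aryl acetate. The fallback returns to the route at 9.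

Step 2. The benzylzinc reagent may add to the free formyl group, and Wurtz-type homocoupling may occur during zinc insertion. Fallback: setting out from 4, Suzuki–Miyaura coupling with commercial (2-formyl-4,5-dimethoxyphenyl)boronic acid (Pd(OAc)2, SPhos, anhydrous K3PO4, toluene, 80 °C) forms the same diarylmethane bond with reversed polarity, so no carbon nucleophile that can attack the aldehyde is present. The fallback returns to the route at 7 and makes no compound outside the list (F0).

**Further compounds**
F1 | step 5 | racemic (E)-2-{2-[(4-hydroxyphenyl)(methoxy)methyl]-4,5-dimethoxybenzylidene}-1,4-bis(2,4-dimethoxyphenyl)butane-1,4-dione | COc1ccc(C(=O)C/C(=C\c2cc(OC)c(OC)cc2C(OC)c2ccc(O)cc2)C(=O)c2ccc(OC)cc2OC)c(OC)c1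
F2 | step 3 | racemic diethyl [1,4-bis(2,4-dimethoxyphenyl)-1,4-dioxobutan-2-yl]phosphonate | CCOP(=O)(OCC)C(CC(=O)c1ccc(OC)cc1OC)C(=O)c1ccc(OC)cc1OC
F0 | step 2 | none | none
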